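**Plan**
1. Retrosynthesis (quinic acid numbering: C1 carries OH and CO2H, C3 the free OH, C4 and C5 the vanilloyl esters): remove the three benzyl groups; take the C3 carbinol back to a ketone; cut the ring bond C1–C2 as an aldol bond; cut the two aroyl esters; take the keto ester carbonyl back to a 1,1-disubstituted alkene; cut C5–C6 to reach D-erythrose and benzyl 2-(bromomethyl)acrylate.
2. Enabling feature: the tertiary C1–OH and the only unacylated secondary oxygen (on C3) are 1,3-related across the C2 methylene; with C3 as a ketone, C1–C2 is an aldol bond, and the C1 oxygen can be tied to C3 in a temporary oxane ring (O, C1, C6, C5, C4, C3), locked as a benzyl ketoside, that carries C2 as an exocyclic enol-ether methylene and masks both carbonyls.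
3. Forward: indium allylation joins the seven-carbon chain; ozonolysis closes the temporary oxane (a 3-deoxyhept-2-ulosonate); ketosidation, iodination, aroylation and dehydroiodination give the 6-methylidene oxane; a mercury-catalysed ring opening/aldol exchanges the oxane for the cyclohexane, the only carbocycle made in the route; reduction and hydrogenolysis finish.
4. Because C3 is a ketone when the ring forms, O4 and O5 are the only free hydroxyls at the acylation stage and receive their final (O-benzyl) vanilloyl groups from one symmetric anhydride before the carbocycle exists; no hydroxyl differentiation is needed on the ring.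
5. Stereochemistry: C4 comes from C2 of D-erythrose; C5 from chelation-controlled allylation; C1 from the chair aldol transition state; C3 from equatorial hydride delivery; C3 of erythrose is sacrificed as the enol-ether carbon.

Key step: step 9

Assumption: D-erythrose, benzyl 2-(bromomethyl)acrylate and 4-(benzyloxy)-3-methoxybenzoic acid are taken as catalogue compounds; the anomeric configuration drawn for 4, 5, 6, 10 and 11 (axial anomeric oxygen, equatorial ester) is the expected thermodynamic one and has no consequence, because this carbon becomes a carbonyl in 12.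

Step 1
Reactants: 1 D-erythrose; 2 benzyl 2-(bromomethyl)acrylate
Product: 3 benzyl 2,3-dideoxy-2-methylidene-D-arabino-heptonate [benzyl (4R,5S,6R)-4,5,6,7-tetrahydroxy-2-methylideneheptanoate]
Conditions: In powder (1.5 equiv), THF/H2O 1:1, rt
Reagents that add atoms: none
Why: Barbier-type indium-mediated allylation of an unprotected aldose in water, in which the new C4 carbinol should be set threo to the neighbouring hydroxyl by addition to the indium chelate of the α-hydroxy aldehyde (Cram chelate control).

Step 2
Reactants: 3 benzyl 2,3-dideoxy-2-methylidene-D-arabino-heptonate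
Product: 4 benzyl 3-deoxy-α-D-arabino-hept-2-ulopyranosonate
Conditions: O3, MeOH, −78 °C; Me2S, −78 °C to rt
Reagents that add atoms: ozone [O-][O+]=O
Why: Ozonolysis of the electron-poor 1,1-disubstituted alkene gives the α-keto ester, which should close with the C6 hydroxyl to the six-membered hemiketal, the resting form of 3-deoxy-2-ulosonic esters, without touching a stereocentre.

Step 3
Reactants: 4 benzyl 3-deoxy-α-D-arabino-hept-2-ulopyranosonate
Product: 5 benzyl (benzyl 3-deoxy-α-D-arabino-hept-2-ulopyranosid)onate
Conditions: BnOH (solvent), Amberlyst 15 (H+ form), 4 Å molecular sieves, 50–60 °C; filter, remove BnOH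
Reagents that add atoms: benzyl alcohol OCc1ccccc1
Why: Fischer-type ketosidation under thermodynamic control should give the pyranoside with axial benzyloxy and equatorial ester (anomeric effect), ester exchange being degenerate in this solvent, so that the oxane is locked without change at C4, C5 or C6.

Step 4
Reactants: 5 benzyl (benzyl 3-deoxy-α-D-arabino-hept-2-ulopyranosid)onate
Product: 6 benzyl (benzyl 3,7-dideoxy-7-iodo-α-D-arabino-hept-2-ulopyranosid)onate
Conditions: PPh3, imidazole, I2, THF, 0 to 50 °C
Reagents that add atoms: iodine II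
Why: Garegg–Samuelsson (Appel-type) iodination should select the only primary hydroxyl, since the two secondary hydroxyls react far more slowly and the anomeric carbon no longer carries a hydroxyl.

Step 5
Reactants: 7 4-(benzyloxy)-3-methoxybenzoic acid
Product: 8 4-(benzyloxy)-3-methoxybenzoyl chloride
Conditions: (COCl)2, DMF (cat.), CH2Cl2, 0 °C to rt; concentrate
Reagents that add atoms: oxalyl chloride ClC(=O)C(=O)Cl
Why: Standard acid chloride formation through the catalytic chloroiminium species, which leaves the aryl benzyl ether intact.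

Step 6
Reactants: 7 4-(benzyloxy)-3-methoxybenzoic acid; 8 4-(benzyloxy)-3-methoxybenzoyl chloride
Product: 9 4-(benzyloxy)-3-methoxybenzoic anhydride
Conditions: Et3N (1.1 equiv), CH2Cl2, 0 °C to rt
Reagents that add atoms: none
Why: Acylation of the triethylammonium carboxylate of 7 by the acid chloride 8 is the standard preparation of a symmetric aromatic anhydride, a single reagent that carries both aroyl groups of the target.

Step 7
Reactants: 6 benzyl (benzyl 3,7-dideoxy-7-iodo-α-D-arabino-hept-2-ulopyranosid)onate; 9 4-(benzyloxy)-3-methoxybenzoic anhydride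
Product: 10 benzyl (benzyl 4,5-di-O-[4-(benzyloxy)-3-methoxybenzoyl]-3,7-dideoxy-7-iodo-α-D-arabino-hept-2-ulopyranosid)onate
Conditions: 9 (2.5 equiv), DMAP (0.3 equiv), pyridine, CH2Cl2, rt; NaHCO3 wash to recover acid 7
Reagents that add atoms: none
Why: DMAP-catalysed acylation by the anhydride should esterify the two equatorial secondary hydroxyls O4 and O5, the only hydroxyls left, with their final aroyl groups, while the chloride-free medium avoids halide exchange at the primary iodide and no stereocentre changes.

Step 8
Reactants: 10 benzyl (benzyl 4,5-di-O-[4-(benzyloxy)-3-methoxybenzoyl]-3,7-dideoxy-7-iodo-α-D-arabino-hept-2-ulopyranosid)onate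
Product: 11 benzyl (2R,4R,5S)-2-(benzyloxy)-4,5-bis{[4-(benzyloxy)-3-methoxybenzoyl]oxy}-6-methylideneoxane-2-carboxylate (the hept-6-enopyranosid-2-ulosonate)
Conditions: AgF, pyridine, rt, dark
Reagents that add atoms: none
Why: Silver-assisted E2 dehydroiodination of the primary iodide toward the ring C6–H is the standard entry to exocyclic enol ethers of pyranosides and tolerates aroyl esters.

Step 9
Reactants: 11 benzyl (2R,4R,5S)-2-(benzyloxy)-4,5-bis{[4-(benzyloxy)-3-methoxybenzoyl]oxy}-6-methylideneoxane-2-carboxylate
Product: 13 benzyl 4,5-di-O-[4-(benzyloxy)-3-methoxybenzoyl]-3-dehydroquinate, via acyclic 7-mercurio-2,6-diketone 12 (not isolated)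
Conditions: Hg(OCOCF3)2 (10 mol%), acetone/H2O 4:1, rt
Reagents that add atoms: water O
Why: Proposed new method: divalent mercury adds to the exocyclic enol ether (mercury at the methylene carbon, water at C6 of the oxane), the resulting hemiketal opens, and the anomeric carbon, now a hemiketal bearing hydroxyl, benzyloxy and the ester, collapses to the α-keto ester with loss of benzyl alcohol, so that both masked carbonyls of 12 appear together with a regiodefined mercury enolate, which adds to the keto ester carbonyl before protodemercuration returns the catalyst. The closest known reaction types are the Ferrier carbocyclization of alkyl aldohex-5-enopyranosides, which closes onto an aldehyde, and the uncatalysed aldol collapse of the enol-pyranose form of 3,7-dideoxyhept-2,6-diulosonate to 3-dehydroquinate; new here is the mercury-catalysed closure of a ketosidic 2-ulosonate ester onto a ketone carbonyl to give a tertiary carbinol. The carbocycle closes by a 6-(enolendo)-exo-trig aldol in which the former methylene carbon becomes C2 and the ring oxygen of the oxane becomes the C1 hydroxyl. The one new stereocentre, C1, should be set in a chair transition state anchored by the two equatorial aroyloxy groups at C4 and C5, with the benzyl ester equatorial and the carbonyl oxygen axial, where mercury can bridge it to the enolate oxygen; this is the sense seen in the aldose series (new hydroxyl trans to the 1,3-related oxygen, here O5). The step needs enolate regiocontrol and chemoselectivity against β-elimination of the O5 aroyloxy group or of the new C1 hydroxyl: the first is fixed by the position of the enol ether and by ring size (only this aldol gives a six-membered ring), the second by the near-neutral aqueous medium and by the fact that neither carbonyl exists before the moment of closure.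

Step 10
Reactants: 13 benzyl 4,5-di-O-[4-(benzyloxy)-3-methoxybenzoyl]-3-dehydroquinate
Product: 14 benzyl 4,5-di-O-[4-(benzyloxy)-3-methoxybenzoyl]quinate
Conditions: LiBH(s-Bu)3 (2.2 equiv), THF, −78 °C; AcOH, −78 °C
Reagents that add atoms: none
Why: Substrate-controlled reduction with a bulky trialkylborohydride, in which the axial C1 oxygen (deprotonated by the first equivalent) blocks the axial trajectory at C3, so hydride should arrive equatorially and give the axial 3-OH cis to O4 and to the C1 oxygen, the cold acidic quench being meant to protonate the C3 alkoxide before the cis O4 aroyl group can migrate.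

Step 11
Reactants: 14 benzyl 4,5-di-O-[4-(benzyloxy)-3-methoxybenzoyl]quinate
Product: 15 Burkinabin C (4,5-di-O-vanilloylquinic acid)
Conditions: H2 (1 atm), Pd/C (10% palladium on carbon), EtOAc/THF, rt
Reagents that add atoms: none
Why: Hydrogenolysis should cleave the benzyl ester and both aryl benzyl ethers under neutral conditions, which avoids O4 to O3 acyl migration and touches no stereocentre.

**Compound list**
1 | D-erythrose (drawn open-chain) | O=C[C@H](O)[C@H](O)CO | starting material
2 | benzyl 2-(bromomethyl)acrylate | C=C(CBr)C(=O)OCc1ccccc1 | starting material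
3 | benzyl (4R,5S,6R)-4,5,6,7-tetrahydroxy-2-methylideneheptanoate | C=C(C[C@@H](O)[C@H](O)[C@H](O)CO)C(=O)OCc1ccccc1 | intermediate
4 | benzyl 3-deoxy-α-D-arabino-hept-2-ulopyranosonate | OC[C@H]1O[C@@](O)(C(=O)OCc2ccccc2)C[C@@H](O)[C@@H]1O | intermediate
5 | benzyl (benzyl 3-deoxy-α-D-arabino-hept-2-ulopyranosid)onate | OC[C@H]1O[C@@](OCc2ccccc2)(C(=O)OCc2ccccc2)C[C@@H](O)[C@@H]1O | intermediate
6 | benzyl (benzyl 3,7-dideoxy-7-iodo-α-D-arabino-hept-2-ulopyranosid)onate | IC[C@H]1O[C@@](OCc2ccccc2)(C(=O)OCc2ccccc2)C[C@@H](O)[C@@H]1O | intermediate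
7 | 4-(benzyloxy)-3-methoxybenzoic acid | COc1cc(C(=O)O)ccc1OCc1ccccc1 | starting material
8 | 4-(benzyloxy)-3-methoxybenzoyl chloride | COc1cc(C(=O)Cl)ccc1OCc1ccccc1 | intermediate
9 | 4-(benzyloxy)-3-methoxybenzoic anhydride | COc1cc(C(=O)OC(=O)c2ccc(OCc3ccccc3)c(OC)c2)ccc1OCc1ccccc1 | intermediate
10 | benzyl (benzyl 4,5-di-O-[4-(benzyloxy)-3-methoxybenzoyl]-3,7-dideoxy-7-iodo-α-D-arabino-hept-2-ulopyranosid)onate | IC[C@H]1O[C@@](OCc2ccccc2)(C(=O)OCc2ccccc2)C[C@@H](OC(=O)c2ccc(OCc3ccccc3)c(OC)c2)[C@@H]1OC(=O)c1ccc(OCc2ccccc2)c(OC)c1 | intermediate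
11 | benzyl (2R,4R,5S)-2-(benzyloxy)-4,5-bis{[4-(benzyloxy)-3-methoxybenzoyl]oxy}-6-methylideneoxane-2-carboxylate | C=C1O[C@@](OCc2ccccc2)(C(=O)OCc2ccccc2)C[C@@H](OC(=O)c2ccc(OCc3ccccc3)c(OC)c2)[C@@H]1OC(=O)c1ccc(OCc2ccccc2)c(OC)c1 | intermediate
12 | benzyl (4R,5S)-4,5-bis{[4-(benzyloxy)-3-methoxybenzoyl]oxy}-2,6-dioxo-7-[(trifluoroacetoxy)mercurio]heptanoate (formed in the flask, not isolated) | O=C(O[C@H](C(=O)C[Hg]OC(=O)C(F)(F)F)[C@H](OC(=O)c1ccc(OCc2ccccc2)c(OC)c1)CC(=O)C(=O)OCc1ccccc1)c1ccc(OCc2ccccc2)c(OC)c1 | intermediate
13 | benzyl 4,5-di-O-[4-(benzyloxy)-3-methoxybenzoyl]-3-dehydroquinate (C1-OH and O4 on one face, CO2Bn and O5 on the other) | COc1cc(C(=O)O[C@@H]2C(=O)C[C@@](O)(C(=O)OCc3ccccc3)C[C@H]2OC(=O)c2ccc(OCc3ccccc3)c(OC)c2)ccc1OCc1ccccc1 | intermediate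
14 | benzyl 4,5-di-O-[4-(benzyloxy)-3-methoxybenzoyl]quinate (C1-OH, C3-OH and O4 on one face, CO2Bn and O5 on the other) | COc1cc(C(=O)O[C@@H]2[C@H](O)C[C@@](O)(C(=O)OCc3ccccc3)C[C@H]2OC(=O)c2ccc(OCc3ccccc3)c(OC)c2)ccc1OCc1ccccc1 | intermediate
15 | Burkinabin C (4,5-di-O-vanilloylquinic acid) | COc1cc(C(=O)O[C@@H]2[C@H](O)C[C@@](O)(C(=O)O)C[C@H]2OC(=O)c2ccc(O)c(OC)c2)ccc1O | target

**Totals**
Total step count: 11. Longest linear sequence: 9 steps (steps 1, 2, 3, 4, 7, 8, 9, 10, 11); steps 5 and 6 are a two-step side branch that joins at step 7.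

**Steps most likely to fail**

Step 9 (proposed new method). The carbon–mercury bond may be protonated before the carbon–carbon bond forms, giving hydration without ring closure; closure onto a hydrated keto ester may be slow; or the aldol may dehydrate after closure. Fallback with known chemistry (enol ether hydrolysis, then amine-catalysed intramolecular aldol of the Hajos–Parrish type): setting out from 11, hydrolysis of the enol ether with aqueous acetic acid in THF should give, after loss of benzyl alcohol from the anomeric hemiketal, the free diketone benzyl (4R,5S)-4,5-bis{[4-(benzyloxy)-3-methoxybenzoyl]oxy}-2,6-dioxoheptanoate F1. Treatment of this with pyrrolidinium acetate at rt should form the enamine of the methyl ketone and close the ring by 6-enolendo aldolization onto the keto ester, a closure that the parent diulosonate undergoes spontaneously, returning to the route at 13.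

Step 10. Hydride may be delivered from the wrong face, the C1 lithium alkoxide may open by retro-aldol, or the O4 aroyl group may migrate to the new C3 alkoxide. Fallback: setting out from 13, silylation of the tertiary hydroxyl (Et3SiOTf, 2,6-lutidine, CH2Cl2, −78 °C) should give benzyl 4,5-di-O-[4-(benzyloxy)-3-methoxybenzoyl]-1-O-triethylsilyl-3-dehydroquinate F2. Luche reduction (NaBH4, CeCl3·7H2O, MeOH, −78 °C) should then give benzyl 4,5-di-O-[4-(benzyloxy)-3-methoxybenzoyl]-1-O-triethylsilylquinate F3, because the axial silyloxy group shields the axial trajectory and the protic medium protonates the alkoxide at once. HF·pyridine in THF removes the silyl group and returns to the route at 14.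

Step 3. Ketosidation of the deactivated, ester-bearing anomeric carbon may stall, or may give furanosides, anomer mixtures or lactones. Fallback: lock the oxane with a sacrificial anomeric acyl group in place of the ketoside. Setting out from 4, iodination as in step 4 should give benzyl 3,7-dideoxy-7-iodo-α-D-arabino-hept-2-ulopyranosonate F4. Forcing aroylation with an excess of chloride 8 (pyridine, DMAP, CH2Cl2, 0 to 40 °C) should esterify O4 and O5 and also cap the tertiary anomeric hydroxyl, as in the peracylation of ulosonic esters, giving benzyl 2,4,5-tri-O-[4-(benzyloxy)-3-methoxybenzoyl]-3,7-dideoxy-7-iodo-α-D-arabino-hept-2-ulopyranosonate F5. AgF in pyridine should then give benzyl (2S,4R,5S)-2,4,5-tris{[4-(benzyloxy)-3-methoxybenzoyl]oxy}-6-methylideneoxane-2-carboxylate F6. Under the conditions of step 9 this should lose acid 7 in place of benzyl alcohol and return to the route at 13.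

**Further compounds**
F1 | step 9 | benzyl (4R,5S)-4,5-bis{[4-(benzyloxy)-3-methoxybenzoyl]oxy}-2,6-dioxoheptanoate | O=C(O[C@H](C(C)=O)[C@H](OC(=O)c1ccc(OCc2ccccc2)c(OC)c1)CC(=O)C(=O)OCc1ccccc1)c1ccc(OCc2ccccc2)c(OC)c1
F2 | step 10 | benzyl 4,5-di-O-[4-(benzyloxy)-3-methoxybenzoyl]-1-O-triethylsilyl-3-dehydroquinate | COc1cc(C(=O)O[C@@H]2C(=O)C[C@@](O[Si](CC)(CC)CC)(C(=O)OCc3ccccc3)C[C@H]2OC(=O)c2ccc(OCc3ccccc3)c(OC)c2)ccc1OCc1ccccc1
F3 | step 10 | benzyl 4,5-di-O-[4-(benzyloxy)-3-methoxybenzoyl]-1-O-triethylsilylquinate | COc1cc(C(=O)O[C@@H]2[C@H](O)C[C@@](O[Si](CC)(CC)CC)(C(=O)OCc3ccccc3)C[C@H]2OC(=O)c2ccc(OCc3ccccc3)c(OC)c2)ccc1OCc1ccccc1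
F4 | step 3 | benzyl 3,7-dideoxy-7-iodo-α-D-arabino-hept-2-ulopyranosonate | IC[C@H]1O[C@@](O)(C(=O)OCc2ccccc2)C[C@@H](O)[C@@H]1O
F5 | step 3 | benzyl 2,4,5-tri-O-[4-(benzyloxy)-3-methoxybenzoyl]-3,7-dideoxy-7-iodo-α-D-arabino-hept-2-ulopyranosonate | IC[C@H]1O[C@@](OC(=O)c2ccc(OCc3ccccc3)c(OC)c2)(C(=O)OCc2ccccc2)C[C@@H](OC(=O)c2ccc(OCc3ccccc3)c(OC)c2)[C@@H]1OC(=O)c1ccc(OCc2ccccc2)c(OC)c1
F6 | step 3 | benzyl (2S,4R,5S)-2,4,5-tris{[4-(benzyloxy)-3-methoxybenzoyl]oxy}-6-methylideneoxane-2-carboxylate | C=C1O[C@@](OC(=O)c2ccc(OCc3ccccc3)c(OC)c2)(C(=O)OCc2ccccc2)C[C@@H](OC(=O)c2ccc(OCc3ccccc3)c(OC)c2)[C@@H]1OC(=O)c1ccc(OCc2ccccc2)c(OC)c1
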